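Readings and results were computed from invented constants, noise included.

Early readings say little: at 0.667 h larch still held 95% of its electrophile, with a scatter of 2 percentage points on each reading. So I read the rate at 4.00 h, where larch, cedar and maple, charged with 0.41 M, 0.54 M and 0.56 M of free base, held 81%, 80% and 82%. These readings show no order with the base, so I gave the base no time of its own and kept two times: the time of the flask, and the time τ in which the electrophile falls by a factor e. I held τ constant as a rough reckoning, although c(nucleophile) is charged at twice c(electrophile) and falls along with it, so the count should run somewhat high. The ratio of the two times is the number of turnovers.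

all flasks: electrophile 0.36 M; protic impurity 0.108 M
- larch: nucleophile 0.72 M; free base 0.41 M; run made earlier
- maple: nucleophile 0.72 M; free base 0.56 M; run made earlier
- cedar: nucleophile 0.72 M; free base 0.54 M; run made earlier
- midnight: nucleophile 0.720 M; free base 0.400 M; time 8.0 h
- winter: nucleophile 0.720 M; free base 0.510 M; time 8.0 h
- spring: nucleophile 0.720 M; free base 0.670 M; time 8.0 h

| run | time / h | electrophile / % | product / % |
|---|---|---|---|
| larch | 0.333 | 100 | 2 |
| larch | 0.667 | 95 | 3 |
| larch | 1.50 | 91 | 8 |
| larch | 4.00 | 81 | 20 |
| maple | 0.500 | 97 | 6 |
| maple | 1.33 | 95 | 6 |
| maple | 2.50 | 88 | 12 |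
| maple | 4.00 | 82 | 21 |
| cedar | 0.333 | 99 | 7 |
| cedar | 0.667 | 96 | 4 |
| cedar | 1.50 | 89 | 9 |
| cedar | 4.00 | 80 | 17 |

(scatter of a reading: 2 percentage points)



1. part of the electrophile that has reacted at the end, midnight
2. part of the electrophile that has reacted at the end, winter
3. part of the electrophile that has reacted at the end, spring
4. what raising the concentration of free base from its lowest to its highest value here does to the part of the electrophile that has reacted (changes below 5 percentage points count as none) (it rises / it falls / no change)

Mean left at 4.00 h: 81.0%

τ = 19.0 h

Turnovers in 8.0 h: 0.421

Reacted: 1 − exp(−turnovers) = 34.4%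

Even if the impurity and the reacted electrophile each took up base mole for mole, they would claim 0.232 M, less than the 0.400 M of midnight. So I expected the same figure in all three flasks.

The forecast gave 34%, 34% and 34%, with no change. Its ground: “the rate shows no visible dependence on base over this range”.

The flasks gave 32.4% at midnight, 32.4% in winter and 32.5% in spring, so no change, with a change of 0.076 points.

    electrophile + nucleophile → acid set free + product (k = 0.0828 /M/h)
    nucleophile + acid set free ⇌ protonated nucleophile, settled at all times (K = 161 /M)
    acid set free + free base ⇌ salt of the base (K = 10400 /M, k = 4.60 /M/h)
    free base ⇌ dormant form (K = 2.50, k = 0.0466 /h)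
    protic impurity + free base → quenched reagent (k = 9.23 /M/h)

Read as turnovers, the 67.5% of electrophile left in spring at 8.00 h comes to 0.393, against the 0.421 I had counted with τ held constant. The product step holds c(nucleophile) to the first power, so I scaled the count for the neighbour, which is spring with 1.8 M of nucleophile instead of 0.720 M. That gave 1.05 turnovers in the same 8.0 h, and so 65.0% reacted. The neighbour gave 63.6%, with 36.4% of its electrophile left and 75.1% of its charged nucleophile still free.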